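Slowness was what I read first in these runs: in the dawn run the substrate lost 22 percentage points in the first 3.00 min and 10 points between 20.0 min and 40.0 min. A tail like that needs a scale, and I took as its zero the symmetric case, substrate and coupling partner consumed from equal charges, first order in each. The recipes stand near it: the excess of coupling partner is 0.200 of the substrate charge, and the protic impurity, if it takes partner one for one, claims 0.0827 of that charge in the dawn run and 0.118 in south.

all flasks: substrate 0.11 M

| charge | coupling partner | protic impurity | remark | time |
|---|---|---|---|---|
| dawn | 1.2 equiv | 0.0091 M | run made earlier |  |
| spring | 1.2 equiv | 0.010 M | run made earlier |  |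
| south-west | 1.20 equiv | 0.0110 M |  | 1.0 h |
| south | 1.20 equiv | 0.0130 M |  | 1.0 h |

- which of these there is most of at the end, counted by the substrate in it, south-west (product / substrate)
- which of these there is most of at the end, counted by the substrate in it, south (product / substrate)
- how much there is at the end of the one of these that leads, in percent of the substrate charged: south-west
- how much there is at the end of the one of these that leads, in percent of the substrate charged: south



In the symmetric case the reciprocal of the fraction of substrate left, less one, grows in proportion to time. I read that slope from each row of this table.

- dawn (time / min: substrate / %, product / %): 3.00: 77.7, 21.4; 6.00: 58.9, 40.4; 12.0: 39.8, 60.9; 20.0: 26.3, 72.6; 40.0: 16.3, 87.0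
- spring (time / min: substrate / %, product / %): 3.00: 77.0, 23.7; 6.00: 59.5, 38.4; 12.0: 42.6, 59.8; 20.0: 27.1, 72.3; 40.0: 13.7, 86.8

(readings scatter by 1 percentage point)

In the first row it read 0.0957 min⁻¹ in the dawn run and 0.0996 min⁻¹ in the spring run. In the fourth row it read 0.140 min⁻¹ and 0.135 min⁻¹, and in the last 0.128 min⁻¹ and 0.157 min⁻¹. The spring run, with more protic impurity, stood lower in the fourth row and higher in the last, so I saw no impurity effect to reckon with. In both runs the first row lay lower than the last, so I took the mean of the last row, nearest the end, as the equal-charge clock, the second-order rate constant times the starting concentration: 0.143 min⁻¹, a reading with its scatter. At 1.0 h it left 10.4% of the substrate, so I expected product to lead at 89.6% in south-west and in south.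

The forecast gave product at 90% in south-west and product at 88.5% in south, widened downward “in case poisoning sets in”, where my clock gave one figure for both.

South-west gave product at 90.6% and south gave product at 90.2%. Moved to south-west's impurity, the dawn run still stood at 86.2% product at its last reading, and moved to south-west's time it stood at 90.9%. Read back from the 9.40% of substrate left in south-west, the clock is 0.161 min⁻¹, a little above mine. The scheme is not my symmetric case, so the clock stays a ruler.

    substrate + coupling partner → product, rate k1*[substrate]*[coupling partner]^0.5 (k = 15.7 M⁻⁰·⁵ h⁻¹)
    coupling partner → decomposed reagent (k = 0.757 h⁻¹)
    coupling partner + protic impurity → quenched reagent (k = 38.6 M⁻¹ h⁻¹)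

In a neighbour of south charged with 0.28 M of substrate, the equivalents of coupling partner and the time held, the clock scaled with the charge to 0.364 min⁻¹ and left 4.38% of the substrate. That neighbour flask held 3.39% of substrate and 96.6% of product.

All runs are simulated with made-up constants.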